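The plan cuts the ring-A side chain at two bonds at once: C5 of ring A to C1', and C2' to C3'. It exploits two facts: C5 is the only unsubstituted aromatic carbon of the methylene-bridged dimer, and C1'–C2' is a two-carbon unit held between ring A and an isopropenyl group with the oxygen on C2', the pattern a vinylboron unit gives when an aryl group adds to its terminal carbon while an alkenyl group migrates to the boron-bearing carbon. One palladium-catalysed conjunctive coupling thus forms both C–C bonds and sets C2' as a C–B stereocentre, oxidised later with retention. Its precursor is the 5-bromo dimer with five MOM ethers and both ketones free.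

Key step: step 7

Remark: ring A is the butanoyl ring (butanoyl on C1, hydroxyls on C2, C4 and C6, bridge on C3, side chain on C5), ring B is the acetyl/methoxy ring, and the side-chain carbons are C1' to C4'. C2' of the target is (R). It is assumed that the antipode of the MandyPhos ligand that gives the (R)-boronate is fixed beforehand on 2-bromo-1,3,5-tris(methoxymethoxy)benzene, both antipodes being available.

Step 1
Reactants: 1 2,4,6-trihydroxytoluene
Product: 2 1-(2,4,6-trihydroxy-3-methylphenyl)ethan-1-one
Conditions: AcCl (1.1 equiv), AlCl3 (3.5 equiv), PhNO2/CH2Cl2, 0 °C to rt; then ice, aq HCl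
Reagents that add atoms: acetyl chloride, CC(=O)Cl
Why: Friedel–Crafts acylation of the electron-rich triol, in which the two free ring carbons of 1 are equivalent by symmetry and the first acyl group (chelated to aluminium) deactivates the ring towards a second acylation.

Step 2
Reactants: 2 1-(2,4,6-trihydroxy-3-methylphenyl)ethan-1-one
Product: 3 1-(2,6-dihydroxy-4-methoxy-3-methylphenyl)ethan-1-one
Conditions: Me2SO4 (1.0 equiv), K2CO3 (1.0 equiv), acetone, rt
Reagents that add atoms: dimethyl sulfate, COS(=O)(=O)OC
Why: Williamson-type O-methylation, selective because the 4-hydroxyl (para to the acetyl group) is the most acidic and the only one not hydrogen-bonded to the carbonyl, so one equivalent of the sulfate should alkylate it first.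

Step 3
Reactants: 3 1-(2,6-dihydroxy-4-methoxy-3-methylphenyl)ethan-1-one
Product: 4 1-[3-[(dimethylamino)methyl]-2,6-dihydroxy-4-methoxy-5-methylphenyl]ethan-1-one
Conditions: N,N-dimethylmethyleneiminium iodide (1.1 equiv), Et3N (1.1 equiv), CH2Cl2, 0 °C to rt
Reagents that add atoms: N,N-dimethylmethyleneiminium iodide (Eschenmoser's salt), C=[N+](C)C.[I-]
Why: Mannich aminomethylation with a preformed iminium salt at the single unsubstituted ring carbon of 3 (between OH and OMe), the most nucleophilic site of the enol-like acylphloroglucinol.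

Step 4
Reactants: 4 1-[3-[(dimethylamino)methyl]-2,6-dihydroxy-4-methoxy-5-methylphenyl]ethan-1-one; 5 1-(2,4,6-trihydroxyphenyl)butan-1-one
Product: 7 1-[3-[(3-acetyl-2,4-dihydroxy-6-methoxy-5-methylphenyl)methyl]-2,4,6-trihydroxyphenyl]butan-1-one, via ortho-quinone methide 6 (not isolated)
Conditions: 5 (3 equiv), 1,4-dioxane, 100 °C, N2 sweep
Reagents that add atoms: none
Why: Thermal loss of dimethylamine from the phenolic Mannich base gives the ortho-quinone methide, which a ring carbon of 5 captures in a conjugate (Friedel–Crafts-type) addition with rearomatisation of both rings; the two nucleophilic carbons of 5 are equivalent, and its excess plus removal of the amine disfavours a second alkylation.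

Step 5
Reactants: 7 1-[3-[(3-acetyl-2,4-dihydroxy-6-methoxy-5-methylphenyl)methyl]-2,4,6-trihydroxyphenyl]butan-1-one
Product: 8 1-[3-[(3-acetyl-2,4-dihydroxy-6-methoxy-5-methylphenyl)methyl]-5-bromo-2,4,6-trihydroxyphenyl]butan-1-one
Conditions: NBS (1.0 equiv), MeCN, −20 to 0 °C, dark
Reagents that add atoms: N-bromosuccinimide, O=C1CCC(=O)N1Br
Why: Electrophilic aromatic bromination at C5 of ring A, the only aromatic C–H of 7 and ortho/para to three hydroxyls, so one equivalent of NBS under cold ionic conditions should substitute there before any ipso attack or side-chain halogenation.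

Step 6
Reactants: 8 1-[3-[(3-acetyl-2,4-dihydroxy-6-methoxy-5-methylphenyl)methyl]-5-bromo-2,4,6-trihydroxyphenyl]butan-1-one
Product: 9 1-[3-[[3-acetyl-6-methoxy-2,4-bis(methoxymethoxy)-5-methylphenyl]methyl]-5-bromo-2,4,6-tris(methoxymethoxy)phenyl]butan-1-one
Conditions: NaH (5.5 equiv), MOMCl (6 equiv), DMF, 0 °C to rt
Reagents that add atoms: chloromethyl methyl ether, COCCl
Why: Williamson etherification of the five phenoxides with a hard electrophile that reacts at oxygen, not carbon; NaH is chosen because four of the five hydroxyls are chelated to a carbonyl group and react incompletely with amine bases.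

Step 7
Reactants: 9 1-[3-[[3-acetyl-6-methoxy-2,4-bis(methoxymethoxy)-5-methylphenyl]methyl]-5-bromo-2,4,6-tris(methoxymethoxy)phenyl]butan-1-one; 10 2-bromopropene; 11 vinylboronic acid pinacol ester
Product: 14 1-[3-[[3-acetyl-6-methoxy-2,4-bis(methoxymethoxy)-5-methylphenyl]methyl]-2,4,6-tris(methoxymethoxy)-5-[(2R)-3-methyl-2-(4,4,5,5-tetramethyl-1,3,2-dioxaborolan-2-yl)but-3-en-1-yl]phenyl]butan-1-one, via isopropenyllithium 12 (not isolated), via lithium isopropenyl(vinyl)pinacolatoborate 13 (not isolated)
Conditions: 10, t-BuLi (1.95 equiv per 10), Et2O, −78 °C; 11 (1.05 equiv per 12), −78 °C to rt; evaporate, THF; then 9 (limiting), Pd(OAc)2 (5 mol %), MandyPhos ligand (1,1'-bis(diarylphosphino)-2,2'-bis[α-(dimethylamino)benzyl]ferrocene, 3,5-xylyl member first, 6 mol %), KOTf (potassium trifluoromethanesulfonate, 3 equiv), THF, 60 °C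
Reagents that add atoms: none
Why: Bromide 9 adds oxidatively to the zerovalent palladium–bisphosphine complex and KOTf strips bromide as insoluble KBr, so the cationic aryl complex of divalent palladium binds the unsubstituted vinyl group of borate 13; this π-activation triggers a 1,2-metallate shift of the isopropenyl group from boron to the boron-bearing vinyl carbon, anti to palladium, and reductive elimination then joins the terminal carbon to C5 of ring A. The closest known reaction type is the palladium-catalysed enantioselective conjunctive cross-coupling of bis(alkenyl)borates with aryl electrophiles to give α-chiral allylic boronates, applied here to a more hindered bromide; no ring is closed. The new stereocentre C2' is set under catalyst control, since the chiral ferrocenyl bisphosphine decides which face of the bound vinyl group palladium occupies and the anti migration then fixes the (R) configuration at the C–B carbon. Three selectivities are needed: the vinyl group, not the 1,1-disubstituted isopropenyl group, must be the π-ligand (it is the less hindered alkene, so isopropenyl migrates); the conjunctive path must beat direct alkenyl transfer to palladium (halide scavenging keeps palladium cationic and alkene-bound); and the ketones must survive (each has two ortho substituents and is twisted out of conjugation, and the slight excess of 11 over 12 leaves no free carbanion). Evaporation before the coupling removes residual volatile 10, which could otherwise act as a competing electrophile, and the MOM ethers are the smallest acetal protection next to the C–Br bond.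

Step 8
Reactants: 14 (R)-allylic boronate of the penta-MOM dimer
Product: 15 1-[3-[[3-acetyl-6-methoxy-2,4-bis(methoxymethoxy)-5-methylphenyl]methyl]-5-[(2R)-2-hydroxy-3-methylbut-3-en-1-yl]-2,4,6-tris(methoxymethoxy)phenyl]butan-1-one
Conditions: 30% H2O2, 3 M NaOH, THF, 0 °C to rt
Reagents that add atoms: hydrogen peroxide, OO
Why: Oxidation of the carbon–boron bond, in which hydroperoxide adds to boron and C2' migrates from boron to oxygen with retention (a 1,2-shift, no allyl transposition) to give the (R)-carbinol; MOM acetals are base-stable and the non-phenolic, doubly ortho-substituted ketones resist cold alkaline peroxide.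

Step 9
Reactants: 15 (R)-carbinol of the penta-MOM dimer
Product: 17 1-[3-[(3-acetyl-2,4-dihydroxy-6-methoxy-5-methylphenyl)methyl]-2,4,6-trihydroxy-5-[(2R)-2-hydroxy-3-methylbut-3-en-1-yl]phenyl]butan-1-one (target), via hexakis(trimethylsilyl) ether 16 (not isolated)
Conditions: TMSOTf (15 equiv), 2,2'-bipyridyl (20 equiv), MeCN, 0 °C to rt; then H2O, rt
Reagents that add atoms: none
Why: Acetal cleavage with a silyl triflate–bipyridyl pair, which converts each aryl MOM ether into the aryl silyl ether while the methoxymethyl unit is captured on bipyridyl nitrogen, after which water cleaves all O–Si bonds; no free Brønsted acid is present, so the phenols should not add to the isopropenyl group and C2' is untouched.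

Compound list
1 | 2,4,6-trihydroxytoluene | Cc1c(O)cc(O)cc1O | starting material
2 | 1-(2,4,6-trihydroxy-3-methylphenyl)ethan-1-one | CC(=O)c1c(O)cc(O)c(C)c1O | intermediate
3 | 1-(2,6-dihydroxy-4-methoxy-3-methylphenyl)ethan-1-one | CC(=O)c1c(O)cc(OC)c(C)c1O | intermediate
4 | 1-[3-[(dimethylamino)methyl]-2,6-dihydroxy-4-methoxy-5-methylphenyl]ethan-1-one | CC(=O)c1c(O)c(CN(C)C)c(OC)c(C)c1O | intermediate
5 | 1-(2,4,6-trihydroxyphenyl)butan-1-one | CCCC(=O)c1c(O)cc(O)cc1O | starting material
6 | 2-acetyl-3-hydroxy-5-methoxy-4-methyl-6-methylidenecyclohexa-2,4-dien-1-one (ortho-quinone methide of ring B) | C=C1C(=O)C(C(C)=O)=C(O)C(C)=C1OC | intermediate (not isolated)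
7 | 1-[3-[(3-acetyl-2,4-dihydroxy-6-methoxy-5-methylphenyl)methyl]-2,4,6-trihydroxyphenyl]butan-1-one | CCCC(=O)c1c(O)cc(O)c(Cc2c(O)c(C(C)=O)c(O)c(C)c2OC)c1O | intermediate
8 | 1-[3-[(3-acetyl-2,4-dihydroxy-6-methoxy-5-methylphenyl)methyl]-5-bromo-2,4,6-trihydroxyphenyl]butan-1-one | CCCC(=O)c1c(O)c(Br)c(O)c(Cc2c(O)c(C(C)=O)c(O)c(C)c2OC)c1O | intermediate
9 | 1-[3-[[3-acetyl-6-methoxy-2,4-bis(methoxymethoxy)-5-methylphenyl]methyl]-5-bromo-2,4,6-tris(methoxymethoxy)phenyl]butan-1-one | CCCC(=O)c1c(OCOC)c(Br)c(OCOC)c(Cc2c(OCOC)c(C(C)=O)c(OCOC)c(C)c2OC)c1OCOC | intermediate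
10 | 2-bromopropene | C=C(C)Br | starting material
11 | vinylboronic acid pinacol ester (2-ethenyl-4,4,5,5-tetramethyl-1,3,2-dioxaborolane) | C=CB1OC(C)(C)C(C)(C)O1 | starting material
12 | isopropenyllithium | [Li]C(C)=C | intermediate (not isolated)
13 | lithium 2-ethenyl-4,4,5,5-tetramethyl-2-(prop-1-en-2-yl)-1,3,2-dioxaborolan-2-uide | [Li+].C=C[B-]1(C(C)=C)OC(C)(C)C(C)(C)O1 | intermediate (not isolated)
14 | 1-[3-[[3-acetyl-6-methoxy-2,4-bis(methoxymethoxy)-5-methylphenyl]methyl]-2,4,6-tris(methoxymethoxy)-5-[(2R)-3-methyl-2-(4,4,5,5-tetramethyl-1,3,2-dioxaborolan-2-yl)but-3-en-1-yl]phenyl]butan-1-one | C=C(C)[C@H](B1OC(C)(C)C(C)(C)O1)Cc1c(OCOC)c(Cc2c(OCOC)c(C(C)=O)c(OCOC)c(C)c2OC)c(OCOC)c(C(=O)CCC)c1OCOC | intermediate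
15 | 1-[3-[[3-acetyl-6-methoxy-2,4-bis(methoxymethoxy)-5-methylphenyl]methyl]-5-[(2R)-2-hydroxy-3-methylbut-3-en-1-yl]-2,4,6-tris(methoxymethoxy)phenyl]butan-1-one | C=C(C)[C@H](O)Cc1c(OCOC)c(Cc2c(OCOC)c(C(C)=O)c(OCOC)c(C)c2OC)c(OCOC)c(C(=O)CCC)c1OCOC | intermediate
16 | hexakis(trimethylsilyl) ether of the target (five aryl O–SiMe3 and the C2' O–SiMe3, (R) at C2') | C=C(C)[C@H](O[Si](C)(C)C)Cc1c(O[Si](C)(C)C)c(Cc2c(O[Si](C)(C)C)c(C(C)=O)c(O[Si](C)(C)C)c(C)c2OC)c(O[Si](C)(C)C)c(C(=O)CCC)c1O[Si](C)(C)C | intermediate (not isolated)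
17 | 1-[3-[(3-acetyl-2,4-dihydroxy-6-methoxy-5-methylphenyl)methyl]-2,4,6-trihydroxy-5-[(2R)-2-hydroxy-3-methylbut-3-en-1-yl]phenyl]butan-1-one | C=C(C)[C@H](O)Cc1c(O)c(Cc2c(O)c(C(C)=O)c(O)c(C)c2OC)c(O)c(C(=O)CCC)c1O | target

Total step count: 9. Longest linear sequence: 9 steps (1 to 17; compounds 5, 10 and 11 enter as purchased materials).

Steps most likely to fail

1. Step 7. The bromide sits between two ortho acetal oxygens on a fully substituted ring, so oxidative addition or alkene binding may stall. Protodebromination or direct alkenyl transfer to palladium would then take over, and face selection could also be poor. Fallback, setting out from 9: Migita–Kosugi–Stille allylation (allyltributylstannane, Pd(P(t-Bu)3)2, CsF, 1,4-dioxane, 100 °C) would give 1-[3-[[3-acetyl-6-methoxy-2,4-bis(methoxymethoxy)-5-methylphenyl]methyl]-2,4,6-tris(methoxymethoxy)-5-(prop-2-en-1-yl)phenyl]butan-1-one F1. Lemieux–Johnson cleavage (OsO4 cat., NaIO4, 2,6-lutidine, dioxane/H2O) would give 2-[3-[[3-acetyl-6-methoxy-2,4-bis(methoxymethoxy)-5-methylphenyl]methyl]-5-butanoyl-2,4,6-tris(methoxymethoxy)phenyl]acetaldehyde F2. An asymmetric Nozaki–Hiyama–Kishi addition of 10 (CrCl2, NiCl2 cat., chiral sulfonamide–oxazoline ligand, Et3N, THF), which is aldehyde-selective in the presence of the two hindered ketones and in which the ligand controls the carbonyl face, would give the (R)-carbinol. The route is rejoined at 15.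

2. Step 4. A second quinone methide may add to the remaining ring-A carbon of the product, or the methylene bridge may exchange to symmetrical dimers at the temperature needed for amine loss. Fallback, setting out from 5: monobromination (NBS, 1.0 equiv, THF, −78 to 0 °C) would give 1-(3-bromo-2,4,6-trihydroxyphenyl)butan-1-one F3, in which bromine blocks the second nucleophilic carbon. Heating F3 with Mannich base 4 under the step 4 conditions (through 6) would give the bromo dimer directly. The route is rejoined at 8 and step 5 is omitted.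

3. Step 9. Acetal removal may be incomplete at the ketone-flanked positions, or a liberated phenol may close onto the side-chain alkene under Lewis-acid activation. Fallback, setting out from 8: etherification with 2-(trimethylsilyl)ethoxymethyl chloride (NaH, DMF) would give 1-[3-[[3-acetyl-6-methoxy-5-methyl-2,4-bis[[2-(trimethylsilyl)ethoxy]methoxy]phenyl]methyl]-5-bromo-2,4,6-tris[[2-(trimethylsilyl)ethoxy]methoxy]phenyl]butan-1-one F4. The conjunctive coupling under the step 7 conditions (through 12 and 13) would give the corresponding (R)-allylic boronate penta-SEM ether F5, and cold alkaline peroxide would give the (R)-carbinol penta-SEM ether F6. Fluoride-induced cleavage (Bu4NF, THF/DMPU, 60 °C) is basic throughout and involves no acid. The route is rejoined at 17.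

Further compounds
F1 | step 7 | 1-[3-[[3-acetyl-6-methoxy-2,4-bis(methoxymethoxy)-5-methylphenyl]methyl]-2,4,6-tris(methoxymethoxy)-5-(prop-2-en-1-yl)phenyl]butan-1-one | C=CCc1c(OCOC)c(Cc2c(OCOC)c(C(C)=O)c(OCOC)c(C)c2OC)c(OCOC)c(C(=O)CCC)c1OCOC
F2 | step 7 | 2-[3-[[3-acetyl-6-methoxy-2,4-bis(methoxymethoxy)-5-methylphenyl]methyl]-5-butanoyl-2,4,6-tris(methoxymethoxy)phenyl]acetaldehyde | O=CCc1c(OCOC)c(Cc2c(OCOC)c(C(C)=O)c(OCOC)c(C)c2OC)c(OCOC)c(C(=O)CCC)c1OCOC
F3 | step 4 | 1-(3-bromo-2,4,6-trihydroxyphenyl)butan-1-one | CCCC(=O)c1c(O)cc(O)c(Br)c1O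
F4 | step 9 | 1-[3-[[3-acetyl-6-methoxy-5-methyl-2,4-bis[[2-(trimethylsilyl)ethoxy]methoxy]phenyl]methyl]-5-bromo-2,4,6-tris[[2-(trimethylsilyl)ethoxy]methoxy]phenyl]butan-1-one | CCCC(=O)c1c(OCOCC[Si](C)(C)C)c(Br)c(OCOCC[Si](C)(C)C)c(Cc2c(OCOCC[Si](C)(C)C)c(C(C)=O)c(OCOCC[Si](C)(C)C)c(C)c2OC)c1OCOCC[Si](C)(C)C
F5 | step 9 | (2R)-allylic pinacol boronate of the penta-SEM dimer (as 14, with SEM in place of each MOM) | C=C(C)[C@H](B1OC(C)(C)C(C)(C)O1)Cc1c(OCOCC[Si](C)(C)C)c(Cc2c(OCOCC[Si](C)(C)C)c(C(C)=O)c(OCOCC[Si](C)(C)C)c(C)c2OC)c(OCOCC[Si](C)(C)C)c(C(=O)CCC)c1OCOCC[Si](C)(C)C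
F6 | step 9 | (2R)-carbinol of the penta-SEM dimer (as 15, with SEM in place of each MOM) | C=C(C)[C@H](O)Cc1c(OCOCC[Si](C)(C)C)c(Cc2c(OCOCC[Si](C)(C)C)c(C(C)=O)c(OCOCC[Si](C)(C)C)c(C)c2OC)c(OCOCC[Si](C)(C)C)c(C(=O)CCC)c1OCOCC[Si](C)(C)C
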